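The decalin is disconnected through both rings at once: the trisubstituted C3=C4 alkene of ring A, flanked by the quaternary C5 and by C10–H, is the retron of a 1,5-diketone (C4 acetyl, C2 ketone). In one operation an intramolecular Michael addition and an aldol condensation of an acyclic, enantiopure 5-silyloxy-undec-3-ene-2,10-dione close ring B (C5–C10 bond) and ring A (C3=C4 bond) and set C5 and C10. Afterwards the C2 carbonyl is removed, the temporary C9 oxygen is used to install C8 and C9 on the rigid trans-decalin, and the arene is oxidised to a hydroxyquinone whose benzilic ester ring contraction gives the cyclopentenone.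

Key step: step 5

Remark: decalin atoms carry terpenoid numbers (C1–C10, C11 = CH2 on C8; the same numbers are used for the acyclic precursors) and β is the face of the C5 methyl; the future C5 centre is carried as both epimers up to step 5 and is left undefined in the SMILES of 4, 5 and 7–10.

Step 1
Reactants: 1 2-(3-chloropropyl)-1,3-dioxolane; 2 3-methylbut-3-en-2-one
Product: 5 6-methyl-7-oxooctanal, via Grignard reagent 3 (not isolated), via keto acetal 4 (not isolated)
Conditions: Mg, THF, reflux; CuBr·SMe2 (5 mol %), 2, THF, −40 °C; then 2 M HCl, THF, 20 °C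
Reagents that add atoms: water, O
Why: Copper-catalysed 1,4-addition of the Grignard reagent to the β-unsubstituted enone followed by acetal hydrolysis in the acidic work-up should deliver the keto aldehyde, whose methyl-bearing centre (future C5) forms as both epimers and is enolised later.

Step 2
Reactants: 5 6-methyl-7-oxooctanal; 6 dimethyl (2-oxopropyl)phosphonate
Product: 8 (3E,5R)-5-(anilinooxy)-9-methylundec-3-ene-2,10-dione, via aminoxy aldehyde 7 (not isolated)
Conditions: PhNO, L-proline (20 mol %), DMSO, 20 °C; then 6, Cs2CO3, 0 °C to 20 °C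
Reagents that add atoms: nitrosobenzene, O=Nc1ccccc1
Why: L-Proline enamine α-aminoxylation should set the future C9 carbinol centre as R through the carboxylic acid-directed transition state, and the in-situ Horner–Wadsworth–Emmons reaction converts the labile aldehyde into the E-enone (C10=C1) without erosion.

Step 3
Reactants: 8 (3E,5R)-5-(anilinooxy)-9-methylundec-3-ene-2,10-dione
Product: 9 (3E,5R)-5-hydroxy-9-methylundec-3-ene-2,10-dione
Conditions: Cu(OAc)2·H2O (30 mol %), EtOH, 20 °C
Reagents that add atoms: none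
Why: Copper-catalysed N–O cleavage of the O-alkyl hydroxylamine should free the γ-hydroxy enone without touching the C–O bond, so the R configuration is retained.

Step 4
Reactants: 9 (3E,5R)-5-hydroxy-9-methylundec-3-ene-2,10-dione
Product: 10 (3E,5R)-5-[(tert-butyldimethylsilyl)oxy]-9-methylundec-3-ene-2,10-dione
Conditions: TBSCl, imidazole, DMF, 20 °C
Reagents that add atoms: tert-butyldimethylsilyl chloride, CC(C)(C)[Si](C)(C)Cl
Why: Silylation of the secondary allylic alcohol protects the γ-hydroxy enone against base-induced isomerisation and provides a large equatorial control element at C9 for step 5.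

Step 5
Reactants: 10 (3E,5R)-5-[(tert-butyldimethylsilyl)oxy]-9-methylundec-3-ene-2,10-dione
Product: 12 (4aS,8R,8aR)-8-[(tert-butyldimethylsilyl)oxy]-4,4a-dimethyl-4a,5,6,7,8,8a-hexahydronaphthalen-2(1H)-one, via diketone 11 (not isolated)
Conditions: KOtBu (0.2 equiv), t-BuOH/THF, 0 °C; then AcOH, pyrrolidine, 50 °C (one pot)
Reagents that add atoms: none
Why: Catalytic KOtBu equilibrates the saturated methyl ketone to its more substituted enolate (C5), which adds to C10 of the enone (the methyl-side enolate could close only an eight-membered ring), and pyrrolidine/AcOH then forms the enamine of the unhindered C2 ketone of diketone 11, which attacks the C4 acetyl carbonyl and loses water (E1cB) to give the C3=C4 enone. The closest known reaction type is the Robinson annulation, here with an intramolecular Michael addition and a Hajos–Parrish-type amine-mediated aldol condensation. Ring B closes by 6-exo-trig Michael addition through a chair transition state and ring A by 6-(enolexo)-exo-trig aldol addition followed by dehydration. C5 and C10 are set in the Michael step by the C9 stereocentre: the OTBS group and the enone arm sit equatorial and the bulky potassium enolate unit takes the equatorial site on C5, so the C5 methyl should become axial and anti to H10 (trans fusion, C9 oxygen α). The step needs aldol regioselectivity (C3 onto C4 and not the acetyl methyl onto C2), secured because the neopentyl-type C4 ketone does not form an enamine, and facial selectivity at C5, secured by the enantiopure C9 centre. The minor C5 epimer is removed by chromatography, and any C10 epimer would converge once C10 becomes epimerisable after step 8.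

Step 6
Reactants: 12 (4aS,8R,8aR)-8-[(tert-butyldimethylsilyl)oxy]-4,4a-dimethyl-4a,5,6,7,8,8a-hexahydronaphthalen-2(1H)-one
Product: 13 (4a′S,8′R,8a′R)-4′,4a′-dimethyl-4a′,5′,6′,7′,8′,8a′-hexahydro-1′H-spiro[1,3-dithiolane-2,2′-naphthalen]-8′-ol
Conditions: HSCH2CH2SH, BF3·OEt2, MeOH, 0 °C to 20 °C
Reagents that add atoms: ethane-1,2-dithiol, SCCS
Why: BF3-promoted dithioketalisation of the enone carbonyl (the double bond cannot migrate past quaternary C5) is combined with acid methanolysis of the silyl ether, so C2 is prepared for reduction and the C9 alcohol is freed with no change at any stereocentre.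

Step 7
Reactants: 13 (4a′S,8′R,8a′R)-4′,4a′-dimethyl-4a′,5′,6′,7′,8′,8a′-hexahydro-1′H-spiro[1,3-dithiolane-2,2′-naphthalen]-8′-ol
Product: 14 (1R,4aS,8aR)-4a,5-dimethyl-1,2,3,4,4a,7,8,8a-octahydronaphthalen-1-ol
Conditions: Raney Ni (W-2), EtOH, reflux
Reagents that add atoms: none
Why: Raney Ni hydrogenolysis of the dithiolane (Mozingo reduction) should replace the C2 carbonyl function by CH2 while the trisubstituted C3=C4 alkene next to C5 stays in place.

Step 8
Reactants: 14 (1R,4aS,8aR)-4a,5-dimethyl-1,2,3,4,4a,7,8,8a-octahydronaphthalen-1-ol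
Product: 15 (4aS,8aR)-4a,5-dimethyl-3,4,4a,7,8,8a-hexahydronaphthalen-1(2H)-one
Conditions: Dess–Martin periodinane, CH2Cl2, 20 °C
Reagents that add atoms: none
Why: Dess–Martin oxidation converts the C9 carbinol into the ketone that activates C8, and C10 keeps its α-hydrogen because the trans ring fusion is expected to be the more stable arrangement.

Step 9
Reactants: 16 1,2,4,5-tetramethoxybenzene
Product: 18 2,3,5,6-tetramethoxybenzaldehyde, via aryllithium 17 (not isolated)
Conditions: n-BuLi, TMEDA, THF, 0 °C; then DMF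
Reagents that add atoms: N,N-dimethylformamide, CN(C)C=O
Why: Directed ortho-lithiation between two methoxy groups of the symmetric arene and formylation with DMF can give only one regioisomer.

Step 10
Reactants: 15 (4aS,8aR)-4a,5-dimethyl-3,4,4a,7,8,8a-hexahydronaphthalen-1(2H)-one; 18 2,3,5,6-tetramethoxybenzaldehyde
Product: 19 (2E,4aS,8aR)-4a,5-dimethyl-2-[(2,3,5,6-tetramethoxyphenyl)methylidene]-3,4,4a,7,8,8a-hexahydronaphthalen-1(2H)-one
Conditions: KOH, EtOH, 60 °C
Reagents that add atoms: none
Why: Claisen–Schmidt aldol condensation can dehydrate only at C8, the sole α-carbon with two hydrogens, and should give the E-benzylidene ketone (aryl anti to the carbonyl) under thermodynamic control.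

Step 11
Reactants: 19 (2E,4aS,8aR)-4a,5-dimethyl-2-[(2,3,5,6-tetramethoxyphenyl)methylidene]-3,4,4a,7,8,8a-hexahydronaphthalen-1(2H)-one
Product: 21 (2R,4aS,8aR)-2,4a,5-trimethyl-2-[(2,3,5,6-tetramethoxyphenyl)methyl]-3,4,4a,7,8,8a-hexahydronaphthalen-1(2H)-one, via lithium enolate 20 (not isolated)
Conditions: Li, NH3(l), THF, −78 °C; then MeI
Reagents that add atoms: iodomethane, CI
Why: Dissolving-metal conjugate reduction gives the C8–C9 lithium enolate regiospecifically, and methylation should occur axially on the α face through a chair-like transition state, which sets C8 with the methyl α and the arylmethyl group β-equatorial (reductive alkylation of an enone).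

Step 12
Reactants: 21 (2R,4aS,8aR)-2,4a,5-trimethyl-2-[(2,3,5,6-tetramethoxyphenyl)methyl]-3,4,4a,7,8,8a-hexahydronaphthalen-1(2H)-one
Product: 22 1,2,4,5-tetramethoxy-3-{[(2R,4aS,8aS)-2,4a,5-trimethyl-1-methylidene-1,2,3,4,4a,7,8,8a-octahydronaphthalen-2-yl]methyl}benzene
Conditions: Ph3PCH3Br, KOtBu, toluene, 110 °C
Reagents that add atoms: methyltriphenylphosphonium bromide, [Br-].C[P+](c1ccccc1)(c1ccccc1)c1ccccc1
Why: Wittig methylenation under forcing conditions should convert the hindered C9 ketone into the exocyclic alkene without touching C8 or C10.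

Step 13
Reactants: 22 1,2,4,5-tetramethoxy-3-{[(2R,4aS,8aS)-2,4a,5-trimethyl-1-methylidene-1,2,3,4,4a,7,8,8a-octahydronaphthalen-2-yl]methyl}benzene
Product: 23 1,2,4,5-tetramethoxy-3-{[(1R,2R,4aS,8aS)-1,2,4a,5-tetramethyl-1,2,3,4,4a,7,8,8a-octahydronaphthalen-2-yl]methyl}benzene
Conditions: H2 (1 atm), PtO2, EtOAc, 20 °C
Reagents that add atoms: none
Why: Heterogeneous hydrogenation should add H2 to the exocyclic alkene from the α face, because axial approach on the β face is blocked by the syn-axial C5 methyl, so the new C9 methyl becomes β (R at C9), while the trisubstituted ring alkene next to C5 is too hindered to be reduced.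

Step 14
Reactants: 23 1,2,4,5-tetramethoxy-3-{[(1R,2R,4aS,8aS)-1,2,4a,5-tetramethyl-1,2,3,4,4a,7,8,8a-octahydronaphthalen-2-yl]methyl}benzene
Product: 24 2,5-dimethoxy-3-{[(1R,2R,4aS,8aS)-1,2,4a,5-tetramethyl-1,2,3,4,4a,7,8,8a-octahydronaphthalen-2-yl]methyl}cyclohexa-2,5-diene-1,4-dione
Conditions: (NH4)2Ce(NO3)6, MeCN/H2O, 0 °C
Reagents that add atoms: water, O
Why: Oxidative demethylation of a para-dimethoxy pair should give the 2,5-dimethoxy-1,4-benzoquinone, either para pair leading to the same product by symmetry, with no stereocentre affected.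

Step 15
Reactants: 24 2,5-dimethoxy-3-{[(1R,2R,4aS,8aS)-1,2,4a,5-tetramethyl-1,2,3,4,4a,7,8,8a-octahydronaphthalen-2-yl]methyl}cyclohexa-2,5-diene-1,4-dione
Product: 25 2-hydroxy-5-methoxy-3-{[(1R,2R,4aS,8aS)-1,2,4a,5-tetramethyl-1,2,3,4,4a,7,8,8a-octahydronaphthalen-2-yl]methyl}cyclohexa-2,5-diene-1,4-dione
Conditions: 60% aq. HClO4, THF, 20 °C
Reagents that add atoms: water, O
Why: Acid hydrolysis of a vinylogous ester is expected at the methoxy group flanked by the bulky alkyl substituent, which is twisted out of conjugation and therefore the more electrophilic position, giving the 2-hydroxy-5-methoxy-3-alkylquinone.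

Step 16
Reactants: 25 2-hydroxy-5-methoxy-3-{[(1R,2R,4aS,8aS)-1,2,4a,5-tetramethyl-1,2,3,4,4a,7,8,8a-octahydronaphthalen-2-yl]methyl}cyclohexa-2,5-diene-1,4-dione
Product: 26 dysidenone A
Conditions: NaOMe, MeOH, 60 °C, under argon
Reagents that add atoms: methanol, CO
Why: Benzilic ester rearrangement of the 1,2,4-triketo tautomer (methoxide adds to the hydroxyl-bearing carbon, the alkyl-bearing carbon migrates to the neighbouring carbonyl) contracts the ring to the methyl hydroxycyclopentenone carboxylate; the remote decalin gives no facial bias at the new carbinol carbon and the ketone α-carbon is expected to equilibrate with the side chain trans to the hydroxyl, so 26 should form together with its 1R,5S ring diastereomer and is isolated by HPLC.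

Compound list
1 | 2-(3-chloropropyl)-1,3-dioxolane | ClCCCC1OCCO1 | starting material
2 | 3-methylbut-3-en-2-one | CC(=O)C(C)=C | starting material
3 | [3-(1,3-dioxolan-2-yl)propyl]magnesium chloride | Cl[Mg]CCCC1OCCO1 | intermediate
4 | 7-(1,3-dioxolan-2-yl)-3-methylheptan-2-one (racemic) | CC(=O)C(C)CCCCC1OCCO1 | intermediate
5 | 6-methyl-7-oxooctanal (racemic) | CC(=O)C(C)CCCCC=O | intermediate
6 | dimethyl (2-oxopropyl)phosphonate | COP(=O)(CC(C)=O)OC | starting material
7 | (2R)-2-(anilinooxy)-6-methyl-7-oxooctanal (both epimers at C6 of the chain) | CC(=O)C(C)CCC[C@@H](ONc1ccccc1)C=O | intermediate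
8 | (3E,5R)-5-(anilinooxy)-9-methylundec-3-ene-2,10-dione (both epimers at C9 of the chain) | CC(=O)C(C)CCC[C@@H](ONc1ccccc1)/C=C/C(C)=O | intermediate
9 | (3E,5R)-5-hydroxy-9-methylundec-3-ene-2,10-dione (both epimers at C9 of the chain) | CC(=O)C(C)CCC[C@@H](O)/C=C/C(C)=O | intermediate
10 | (3E,5R)-5-[(tert-butyldimethylsilyl)oxy]-9-methylundec-3-ene-2,10-dione (both epimers at C9 of the chain) | CC(=O)C(C)CCC[C@@H](O[Si](C)(C)C(C)(C)C)/C=C/C(C)=O | intermediate
11 | 1-[(1S,2R,3R)-3-[(tert-butyldimethylsilyl)oxy]-1-methyl-2-(2-oxopropyl)cyclohexyl]ethan-1-one (acetyl trans to oxopropyl, oxopropyl trans to silyloxy) | CC(=O)[C@@]1(C)CCC[C@@H](O[Si](C)(C)C(C)(C)C)[C@@H]1CC(C)=O | intermediate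
12 | (4aS,8R,8aR)-8-[(tert-butyldimethylsilyl)oxy]-4,4a-dimethyl-4a,5,6,7,8,8a-hexahydronaphthalen-2(1H)-one (trans-fused, 5β-methyl, 10α-H, 9α-silyloxy) | C1CC[C@]2(C)C(C)=CC(=O)C[C@H]2[C@@H]1O[Si](C)(C)C(C)(C)C | intermediate
13 | (4a′S,8′R,8a′R)-4′,4a′-dimethyl-4a′,5′,6′,7′,8′,8a′-hexahydro-1′H-spiro[1,3-dithiolane-2,2′-naphthalen]-8′-ol | C1CC[C@]2(C)C(C)=CC3(SCCS3)C[C@H]2[C@@H]1O | intermediate
14 | (1R,4aS,8aR)-4a,5-dimethyl-1,2,3,4,4a,7,8,8a-octahydronaphthalen-1-ol | C1CC[C@]2(C)C(C)=CCC[C@H]2[C@@H]1O | intermediate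
15 | (4aS,8aR)-4a,5-dimethyl-3,4,4a,7,8,8a-hexahydronaphthalen-1(2H)-one (trans-fused) | C1CC[C@]2(C)C(C)=CCC[C@H]2C1=O | intermediate
16 | 1,2,4,5-tetramethoxybenzene | COc1cc(OC)c(OC)cc1OC | starting material
17 | (2,3,5,6-tetramethoxyphenyl)lithium | [Li]c1c(OC)c(OC)cc(OC)c1OC | intermediate
18 | 2,3,5,6-tetramethoxybenzaldehyde | O=Cc1c(OC)c(OC)cc(OC)c1OC | intermediate
19 | (2E,4aS,8aR)-4a,5-dimethyl-2-[(2,3,5,6-tetramethoxyphenyl)methylidene]-3,4,4a,7,8,8a-hexahydronaphthalen-1(2H)-one | COc1cc(OC)c(OC)c(/C=C2\CC[C@]3(C)C(C)=CCC[C@H]3C2=O)c1OC | intermediate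
20 | C8–C9 lithium enolate from conjugate reduction of 19 (5β-methyl, 10α-H) | COc1cc(OC)c(OC)c(CC2=C(O[Li])[C@@H]3CCC=C(C)[C@@]3(C)CC2)c1OC | intermediate
21 | (2R,4aS,8aR)-2,4a,5-trimethyl-2-[(2,3,5,6-tetramethoxyphenyl)methyl]-3,4,4a,7,8,8a-hexahydronaphthalen-1(2H)-one (8α-methyl, 8β-arylmethyl) | COc1cc(OC)c(OC)c(C[C@@]2(C)CC[C@]3(C)C(C)=CCC[C@H]3C2=O)c1OC | intermediate
22 | 1,2,4,5-tetramethoxy-3-{[(2R,4aS,8aS)-2,4a,5-trimethyl-1-methylidene-1,2,3,4,4a,7,8,8a-octahydronaphthalen-2-yl]methyl}benzene | COc1cc(OC)c(OC)c(C[C@@]2(C)CC[C@]3(C)C(C)=CCC[C@H]3C2=C)c1OC | intermediate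
23 | 1,2,4,5-tetramethoxy-3-{[(1R,2R,4aS,8aS)-1,2,4a,5-tetramethyl-1,2,3,4,4a,7,8,8a-octahydronaphthalen-2-yl]methyl}benzene (9β-methyl) | COc1cc(OC)c(OC)c(C[C@@]2(C)CC[C@]3(C)C(C)=CCC[C@H]3[C@H]2C)c1OC | intermediate
24 | 2,5-dimethoxy-3-{[(1R,2R,4aS,8aS)-1,2,4a,5-tetramethyl-1,2,3,4,4a,7,8,8a-octahydronaphthalen-2-yl]methyl}cyclohexa-2,5-diene-1,4-dione | COC1=CC(=O)C(OC)=C(C[C@@]2(C)CC[C@]3(C)C(C)=CCC[C@H]3[C@H]2C)C1=O | intermediate
25 | 2-hydroxy-5-methoxy-3-{[(1R,2R,4aS,8aS)-1,2,4a,5-tetramethyl-1,2,3,4,4a,7,8,8a-octahydronaphthalen-2-yl]methyl}cyclohexa-2,5-diene-1,4-dione | COC1=CC(=O)C(O)=C(C[C@@]2(C)CC[C@]3(C)C(C)=CCC[C@H]3[C@H]2C)C1=O | intermediate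
26 | dysidenone A, methyl (1S,5R)-1-hydroxy-3-methoxy-4-oxo-5-{[(1R,2R,4aS,8aS)-1,2,4a,5-tetramethyl-1,2,3,4,4a,7,8,8a-octahydronaphthalen-2-yl]methyl}cyclopent-2-ene-1-carboxylate | COC(=O)[C@]1(O)C=C(OC)C(=O)[C@@H]1C[C@@]1(C)CC[C@]2(C)C(C)=CCC[C@H]2[C@H]1C | target

Total step count: 16. Longest linear sequence: 15 steps (steps 1–8 and 10–16; step 9 is a one-step side branch).

Steps most likely to fail

Step 5. The C9 silyloxy centre may discriminate poorly between the two faces of the C5 enolate (the C5 epimer leads into the enantiomeric series), and the aldol closure may run through the acetyl methyl onto C2. The fallback sets out from 10 and puts C5 under reagent control. Condensation of the saturated ketone with (R)-1-phenylethylamine (4 Å sieves, toluene) gives the ketimine F1. On warming, its secondary enamine tautomer adds to the enone in an aza-ene-type intramolecular Michael addition to give the cyclised ketimine F2. Hydrolysis with aqueous AcOH gives diketone 11, where the sequence comes back to the route; 11 is then condensed with pyrrolidine/AcOH to 12 in a separate operation. The amine enantiomer is the one expected to reinforce the substrate bias.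

Step 16. The delocalised hydroxyquinone anion may resist addition of methoxide, so that the rearrangement stalls. The fallback sets out from 25 and uses the irreversible benzilic acid variant: aqueous LiOH in THF, then acidification, should give the ring-contracted hydroxy acid F3, driven by carboxylate formation. Esterification with Me3SiCHN2 in MeOH/toluene comes back to the route at 26. The absence of facial control at the new carbinol carbon remains, and 26 is again separated from its ring diastereomer.

Step 13. Hydrogen may be delivered to the wrong face of the exocyclic alkene, or the double bond may migrate into the ring on the metal surface before reduction. The fallback sets out from 22 and replaces hydrogenation by hydroboration with a bulky borane that cannot isomerise the alkene. 9-BBN in THF should add to the exocyclic alkene only, from the α face, to give the B-alkyl borane F4. Oxidation with NaOH/H2O2 gives the primary alcohol F5, I2/PPh3/imidazole gives the primary iodide F6, and reduction with Bu3SnH/AIBN in toluene at 80 °C comes back to the route at 23.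

Further compounds
F1 | step 5 | ketimine of 10 with (R)-1-phenylethylamine | CC(=N[C@H](C)c1ccccc1)C(C)CCC[C@@H](O[Si](C)(C)C(C)(C)C)/C=C/C(C)=O
F2 | step 5 | cyclised ketimine, the N-[(R)-1-phenylethyl]imine of 11 | CC(=N[C@H](C)c1ccccc1)[C@@]1(C)CCC[C@@H](O[Si](C)(C)C(C)(C)C)[C@@H]1CC(C)=O
F3 | step 16 | (1S,5R)-1-hydroxy-3-methoxy-4-oxo-5-{[(1R,2R,4aS,8aS)-1,2,4a,5-tetramethyl-1,2,3,4,4a,7,8,8a-octahydronaphthalen-2-yl]methyl}cyclopent-2-ene-1-carboxylic acid | OC(=O)[C@]1(O)C=C(OC)C(=O)[C@@H]1C[C@@]1(C)CC[C@]2(C)C(C)=CCC[C@H]2[C@H]1C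
F4 | step 13 | B-alkyl-9-borabicyclo[3.3.1]nonane from 22 (boron on the C9 methylene, 9β) | COc1cc(OC)c(OC)c(C[C@@]2(C)CC[C@]3(C)C(C)=CCC[C@H]3[C@H]2CB2C3CCCC2CCC3)c1OC
F5 | step 13 | primary alcohol, 9β-hydroxymethyl analogue of 23 | COc1cc(OC)c(OC)c(C[C@@]2(C)CC[C@]3(C)C(C)=CCC[C@H]3[C@H]2CO)c1OC
F6 | step 13 | primary iodide, 9β-iodomethyl analogue of 23 | COc1cc(OC)c(OC)c(C[C@@]2(C)CC[C@]3(C)C(C)=CCC[C@H]3[C@H]2CI)c1OC
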